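**Retrosynthetic overview**
1. The target, a cis-(3R,4R)-isoflavan-4-ol, comes from the racemic isoflavanone by one asymmetric transfer hydrogenation under dynamic kinetic resolution, which sets both stereocentres in the last step.
2. The isoflavanone comes from a C3–C1' bond between two normally nucleophilic carbons: the chroman-4-one α-carbon is made electrophilic as an enolonium (silyl enol ether + PhI(OAc)2/BF3·OEt2) and is attacked by the unprotected, already prenylated ring B phenol at its carbon para to OH.
3. The ring B arene comes from 2-bromo-5-methoxyphenol and prenyl bromide; the ring A/C partner comes from 5,7-dihydroxychroman-4-one by 7-O-methylation and bis-silylation.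
4. Ring order: the benzopyranone (rings A and C) is bought preformed and ring B is attached in the key step; no ring is built.

Assumption: 5,7-dihydroxychroman-4-one (1) is taken as a catalogue compound (otherwise two steps from phloroglucinol and 3-chloropropanoic acid).

**Step 1**
Reactants: 1 5,7-dihydroxychroman-4-one
Product: 2 5-hydroxy-7-methoxychroman-4-one
Conditions: MeI (1.1 equiv), K2CO3 (1.2 equiv), acetone, 56 °C
Reagents that add atoms: iodomethane, CI
Why: Williamson O-methylation, selective because the 7-OH (para to the carbonyl) is the most acidic phenol while the 5-OH is locked in a hydrogen bond to the C4 carbonyl and stays free with one equivalent of MeI.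

**Step 2**
Reactants: 2 5-hydroxy-7-methoxychroman-4-one
Product: 3 7-methoxy-4,5-bis(trimethylsilyloxy)-2H-chromene
Conditions: TMSOTf (2.4 equiv), Et3N (3 equiv), CH2Cl2, 0 °C to rt; pentane, filtration, used crude
Reagents that add atoms: trimethylsilyl trifluoromethanesulfonate, C[Si](C)(C)OS(=O)(=O)C(F)(F)F
Why: Silyl enol ether formation by soft enolisation, with C3 the only enolisable position and the phenol silylated at the same time so that no free OH of ring A meets the oxidant in step 4.

**Step 3**
Reactants: 4 2-bromo-5-methoxyphenol; 5 1-bromo-3-methylbut-2-ene (prenyl bromide)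
Product: 7 5-methoxy-2-(3-methylbut-2-en-1-yl)phenol, via lithium 2-lithio-5-methoxyphenoxide 6 (not isolated)
Conditions: n-BuLi (2.1 equiv), THF, −78 to 0 °C; CuBr·SMe2 (10 mol%), then 5 (1.05 equiv), −78 °C to rt; 1 M HCl, 0 °C
Reagents that add atoms: none
Why: Bromine–lithium exchange on the lithium phenoxide followed by CuBr·SMe2-catalysed SN2 allylic alkylation, in which the aryl–metal carbon is far more nucleophilic than the phenoxide oxygen and attacks the unhindered CH2 end of prenyl bromide, so the linear C-prenyl phenol forms at the position fixed by the bromine.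

**Step 4**
Reactants: 3 7-methoxy-4,5-bis(trimethylsilyloxy)-2H-chromene; 7 5-methoxy-2-(3-methylbut-2-en-1-yl)phenol
Product: 10 rac-5-hydroxy-3-[4-hydroxy-2-methoxy-5-(3-methylbut-2-en-1-yl)phenyl]-7-methoxychroman-4-one, via enolonium acetate 8 (not isolated), via 5-O-trimethylsilyl isoflavanone 9 (not isolated)
Conditions: PhI(OAc)2 (1.05 equiv), BF3·OEt2 (1.5 equiv), CH2Cl2, −78 °C, slow addition of 3, 10 min; then 7 (2.5 equiv, excess recovered), −78 to −40 °C; aq NaHCO3; THF/1 M aq citric acid, rt, 15 min
Reagents that add atoms: none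
Why: Proposed new method: enolonium umpolung α-arylation, in which PhI(OAc)2/BF3·OEt2 turns the silyl enol ether at −78 °C into an O-iodanyl enol whose C3 is an α-keto cation equivalent, and the most nucleophilic carbon of 7 (para to OH, ortho to OMe, the only doubly activated unhindered site, well above the unactivated prenyl alkene in π-nucleophilicity) attacks C3 in a Friedel–Crafts-type substitution with loss of PhI, the closest known reaction types being arylation of preformed ketone enolonium species with indoles, their allylation with allylsilanes, and BF3-mediated C-alkylation of free resorcinols; C3 is deliberately formed racemic.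

**Step 5**
Reactants: 10 rac-5-hydroxy-3-[4-hydroxy-2-methoxy-5-(3-methylbut-2-en-1-yl)phenyl]-7-methoxychroman-4-one
Product: 11 (3R,4R)-3-[4-hydroxy-2-methoxy-5-(3-methylbut-2-en-1-yl)phenyl]-7-methoxychromane-4,5-diol (cis)
Conditions: RuCl[(R,R)-TsDPEN](p-cymene) (2 mol%), HCO2H (3 equiv)/Et3N (6 equiv), EtOAc, 40 °C; aq NaHCO3; Et3N-deactivated silica
Reagents that add atoms: none
Why: Noyori asymmetric transfer hydrogenation with dynamic kinetic resolution, in which C3 epimerises through the enol in the amine-rich medium and the (R,R)-catalyst reduces the (3R)-ketone much faster, delivering hydride to the C4 face anti to the 3-aryl group, so 4R (aryl ketone to R-carbinol with the (R,R)-ligand, as for acetophenone and chroman-4-one) and 3R are set together as the cis-alcohol while the isolated prenyl alkene is untouched.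

**Compound list**
1 | 5,7-dihydroxychroman-4-one | Oc1cc(O)c2c(c1)OCCC2=O | starting material
2 | 5-hydroxy-7-methoxychroman-4-one | COc1cc(O)c2c(c1)OCCC2=O | intermediate
3 | 7-methoxy-4,5-bis(trimethylsilyloxy)-2H-chromene | COc1cc(O[Si](C)(C)C)c2c(c1)OCC=C2O[Si](C)(C)C | intermediate
4 | 2-bromo-5-methoxyphenol | COc1ccc(Br)c(O)c1 | starting material
5 | 1-bromo-3-methylbut-2-ene (prenyl bromide) | CC(C)=CCBr | starting material
6 | lithium 2-lithio-5-methoxyphenoxide | COc1ccc([Li])c(O[Li])c1 | intermediate (not isolated)
7 | 5-methoxy-2-(3-methylbut-2-en-1-yl)phenol | COc1ccc(CC=C(C)C)c(O)c1 | intermediate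
8 | acetoxy{[7-methoxy-5-(trimethylsilyloxy)-2H-chromen-4-yl]oxy}(phenyl)-λ3-iodane (enolonium acetate, drawn O-bound, BF3-activated, electrophilic at C3) | COc1cc(O[Si](C)(C)C)c2c(c1)OCC=C2OI(OC(C)=O)c1ccccc1 | intermediate (not isolated)
9 | rac-3-[4-hydroxy-2-methoxy-5-(3-methylbut-2-en-1-yl)phenyl]-7-methoxy-5-(trimethylsilyloxy)chroman-4-one | COc1cc(O[Si](C)(C)C)c2c(c1)OCC(c1cc(CC=C(C)C)c(O)cc1OC)C2=O | intermediate (not isolated)
10 | rac-5-hydroxy-3-[4-hydroxy-2-methoxy-5-(3-methylbut-2-en-1-yl)phenyl]-7-methoxychroman-4-one | COc1cc(O)c2c(c1)OCC(c1cc(CC=C(C)C)c(O)cc1OC)C2=O | intermediate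
11 | (3R,4R)-3-[4-hydroxy-2-methoxy-5-(3-methylbut-2-en-1-yl)phenyl]-7-methoxychromane-4,5-diol (cis) | COc1cc(O)c2c(c1)OC[C@@H](c1cc(CC=C(C)C)c(O)cc1OC)[C@H]2O | target

**Count**
Total steps: 5. Longest linear sequence: 4 steps (1 → 2 → 3 → 10 → 11); step 3 is a one-step side branch.

**Three steps most likely to fail**

Step 4 (key coupling). The enolonium may collapse to the chromone by loss of a C2 hydrogen before it is trapped. It may also be intercepted by the prenyl alkene or the phenol oxygen of 7, and residual trivalent iodine may oxidise the electron-rich prenylphenol. The fallback sets out from 3 and 4 and comes back at 10. Enolonium 8 is made from 3 exactly as before but is trapped with 2-bromo-5-methoxyphenol 4, which has no alkene and is harder to oxidise. This gives rac-3-(5-bromo-4-hydroxy-2-methoxyphenyl)-7-methoxy-5-(trimethylsilyloxy)chroman-4-one F1, which is hydrolysed in the work-up to rac-3-(5-bromo-4-hydroxy-2-methoxyphenyl)-5-hydroxy-7-methoxychroman-4-one F2. The prenyl group is then put on last by Stille coupling of F2 with tributyl(3-methylbut-2-en-1-yl)stannane (Pd(PPh3)4, DMF, 90 °C), which gives 10.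

Step 5 (reduction). The 5-OH is hydrogen-bonded to the C4 carbonyl and may make the ketone too unreactive for clean, selective hydride transfer. The fallback sets out from 10 and comes back at 11. Both phenols are silylated (TBSOTf, 2,6-lutidine, CH2Cl2, −20 °C) to give rac-5-(tert-butyldimethylsilyloxy)-3-[4-(tert-butyldimethylsilyloxy)-2-methoxy-5-(3-methylbut-2-en-1-yl)phenyl]-7-methoxychroman-4-one F3, which no longer has the chelate. The same transfer hydrogenation with RuCl[(R,R)-TsDPEN](p-cymene) under dynamic kinetic resolution gives (3R,4R)-5-(tert-butyldimethylsilyloxy)-3-[4-(tert-butyldimethylsilyloxy)-2-methoxy-5-(3-methylbut-2-en-1-yl)phenyl]-7-methoxychroman-4-ol F4. Desilylation with TBAF buffered with AcOH (THF, 0 °C) avoids the acid that would ionise the benzylic alcohol or cyclise the prenyl phenol, and gives 11.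

Step 3 (prenylation). The dianion may be alkylated in part by the 1-bromobutane formed in the exchange, at oxygen, or at the tertiary end of the allyl unit. The fallback sets out from 4 and comes back at 7. The roles of the partners are reversed: the aryl bromide 4 is the electrophile in a Stille cross-coupling with tributyl(3-methylbut-2-en-1-yl)stannane (Pd(PPh3)4, DMF, 100 °C), which gives 7 directly; no new compound arises on this way (F0).

**Further compounds**
F1 | step 4 | rac-3-(5-bromo-4-hydroxy-2-methoxyphenyl)-7-methoxy-5-(trimethylsilyloxy)chroman-4-one | COc1cc(O[Si](C)(C)C)c2c(c1)OCC(c1cc(Br)c(O)cc1OC)C2=O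
F2 | step 4 | rac-3-(5-bromo-4-hydroxy-2-methoxyphenyl)-5-hydroxy-7-methoxychroman-4-one | COc1cc(O)c2c(c1)OCC(c1cc(Br)c(O)cc1OC)C2=O
F3 | step 5 | rac-5-(tert-butyldimethylsilyloxy)-3-[4-(tert-butyldimethylsilyloxy)-2-methoxy-5-(3-methylbut-2-en-1-yl)phenyl]-7-methoxychroman-4-one | COc1cc(O[Si](C)(C)C(C)(C)C)c2c(c1)OCC(c1cc(CC=C(C)C)c(O[Si](C)(C)C(C)(C)C)cc1OC)C2=O
F4 | step 5 | (3R,4R)-5-(tert-butyldimethylsilyloxy)-3-[4-(tert-butyldimethylsilyloxy)-2-methoxy-5-(3-methylbut-2-en-1-yl)phenyl]-7-methoxychroman-4-ol | COc1cc(O[Si](C)(C)C(C)(C)C)c2c(c1)OC[C@@H](c1cc(CC=C(C)C)c(O[Si](C)(C)C(C)(C)C)cc1OC)[C@H]2O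
F0 | step 3 | none | none
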